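**Plan**

1. The target is a 3,3''-biflavanone: unit A (5,7-dihydroxy, 2S,3R, 2,3-trans) and unit B (5-hydroxy-7-methoxy, 2''S,3''S, 2'',3''-cis). The retrosynthesis first returns the cis unit B to a flavone (C2''=C3''), which is reduced last because the cis arrangement is kinetic and epimerisable.
2. Ring C of unit A is then cut at O1–C2 and C4–C4a, giving free phloroglucinol and an α-(flavon-3-yl)-4-methoxycinnamoyl chloride. The C3–C3'' bond is cut last, giving a 3-iodoflavone and an α-stannyl cinnamate.
3. The feature that allows the annulation is ring A of unit A: C4a lies between C5–OH and C8a–O1, so phloroglucinol (three equivalent CH, each flanked by two OH) is a 1,3-C,O-bis-nucleophile. C4–C3–C2 is the matching enoyl 1,3-bis-electrophile, with C2 activated by the 4-methoxyphenyl group.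
4. Forward: the flavone ring of unit B is present from the start; C3''–C3 is joined by Stille coupling; ring C of unit A is closed in one flask by a [3+3] annulation; ring C of unit B is saturated last.
5. Stereochemistry: C2 by alkaloid-catalysed oxa-Michael addition, C3 by thermodynamic protonation (trans), C2''/C3'' by syn hydrogenation with the face relayed from C3 through allylic 1,3-strain.

Key step: step 7

Remark: 4',5,7-trimethoxyflavone, 4-ethynylanisole and phloroglucinol are taken as purchasable; step 7 is run in one flask with no work-up or isolation between reagent additions.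

**Step 1**
Reactants: 1 1-ethynyl-4-methoxybenzene
Product: 3 tert-butyl 3-(4-methoxyphenyl)prop-2-ynoate, via lithium acetylide 2 (not isolated)
Conditions: n-BuLi, THF, −78 °C; Boc2O, −78 °C → rt; H2O
Reagents that add atoms: di-tert-butyl dicarbonate CC(C)(C)OC(=O)OC(=O)OC(C)(C)C
Why: Deprotonation of the terminal alkyne and C-acylation of the lithium acetylide with Boc2O is a standard route to tert-butyl alkynoates, and no stereocentre is formed.

**Step 2**
Reactants: 3 tert-butyl 3-(4-methoxyphenyl)prop-2-ynoate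
Product: 4 tert-butyl (E)-3-(4-methoxyphenyl)-2-(tributylstannyl)prop-2-enoate
Conditions: Bu3SnH, Pd(PPh3)4 (2 mol %), THF, 0 °C → rt
Reagents that add atoms: tributyltin hydride CCCC[SnH](CCCC)CCCC
Why: Palladium-catalysed hydrostannation of aryl propiolates is a syn addition that places tin on the carbon next to the ester, which fixes the alkene geometry (tin trans to the aryl group) that the later coupling transfers with retention.

**Step 3**
Reactants: 5 5,7-dimethoxy-2-(4-methoxyphenyl)-4H-chromen-4-one
Product: 7 3-iodo-5,7-dimethoxy-2-(4-methoxyphenyl)-4H-chromen-4-one, via 3-lithioflavone 6 (not isolated)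
Conditions: LiN(i-Pr)2, THF, −78 °C; I2, −78 °C → rt
Reagents that add atoms: iodine II
Why: Directed lithiation of the flavone at C3 (the vinylic C–H next to the C4 carbonyl) followed by iodine quench places the halide at the future C3'' and avoids the electron-rich ring carbons that an electrophilic iodination could attack.

**Step 4**
Reactants: 7 3-iodo-5,7-dimethoxy-2-(4-methoxyphenyl)-4H-chromen-4-one
Product: 9 5-hydroxy-3-iodo-7-methoxy-2-(4-methoxyphenyl)-4H-chromen-4-one, via dichloroboryl ether 8 (not isolated)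
Conditions: BCl3, CH2Cl2, −78 → 0 °C; H2O
Reagents that add atoms: none
Why: BCl3 chelates the C4 carbonyl and cleaves only the peri 5-methoxy group (chelation-controlled demethylation of 5-methoxyflavones), leaving the 7- and 4'-methyl ethers that the target keeps.

**Step 5**
Reactants: 9 5-hydroxy-3-iodo-7-methoxy-2-(4-methoxyphenyl)-4H-chromen-4-one; 4 tert-butyl (E)-3-(4-methoxyphenyl)-2-(tributylstannyl)prop-2-enoate
Product: 10 tert-butyl (Z)-2-[5-hydroxy-7-methoxy-2-(4-methoxyphenyl)-4-oxo-4H-chromen-3-yl]-3-(4-methoxyphenyl)prop-2-enoate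
Conditions: Pd(PPh3)4 (10 mol %), CuI (20 mol %), CsF, DMF, 45 °C
Reagents that add atoms: none
Why: Stille coupling of a 3-iodoflavone with an α-stannyl acrylate, with CuI and CsF to speed transmetalation of hindered partners, should form the C3''–C3 bond with retention of alkene geometry.

**Step 6**
Reactants: 10 tert-butyl (Z)-2-[5-hydroxy-7-methoxy-2-(4-methoxyphenyl)-4-oxo-4H-chromen-3-yl]-3-(4-methoxyphenyl)prop-2-enoate
Product: 12 (Z)-2-[5-hydroxy-7-methoxy-2-(4-methoxyphenyl)-4-oxo-4H-chromen-3-yl]-3-(4-methoxyphenyl)prop-2-enoyl chloride, via carboxylic acid 11 (not isolated)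
Conditions: SOCl2 (neat), rt; evaporation, crude used directly
Reagents that add atoms: thionyl chloride O=S(Cl)Cl
Why: Thionyl chloride converts tert-butyl esters directly into acid chlorides (acid-induced loss of the tert-butyl group, then chlorination of the acid), which avoids a basic hydrolysis next to the flavone, and the hydrogen-bonded 5-OH is not expected to react.

**Step 7**
Reactants: 12 (Z)-2-[5-hydroxy-7-methoxy-2-(4-methoxyphenyl)-4-oxo-4H-chromen-3-yl]-3-(4-methoxyphenyl)prop-2-enoyl chloride; 13 benzene-1,3,5-triol (phloroglucinol)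
Product: 16 (2S,3R)-5,7-dihydroxy-3-[5-hydroxy-7-methoxy-2-(4-methoxyphenyl)-4-oxo-4H-chromen-3-yl]-2-(4-methoxyphenyl)chroman-4-one, via O-borylated chalcone 14 (not isolated), via free chalcone 15 (not isolated)
Conditions: BCl3 (4.5 equiv), ClCH2CH2Cl, 0 → 45 °C; MeOH, −20 °C, evaporation; quinine or quinidine (30 mol %, the pseudoenantiomer that gives 2S), PhCl, rt
Reagents that add atoms: none
Why: Proposed new method: BCl3 converts every phenolic OH of 13 and the 5-OH of 12 into ArO–BCl2 groups, and the boron on a phloroglucinol oxygen binds the acid chloride and hands the acyl group to the neighbouring ring carbon (boron-tethered Friedel–Crafts acylation, C4–C4a), giving 14 in which no free OH is left to cyclise; methanol then removes boron as volatile B(OMe)3 and frees chalcone 15, in which the alkaloid activates an ortho OH as a hydrogen-bonded ion pair that adds to C2 (O1–C2). The closest known reaction types are the BCl3-mediated ortho-acylation of phenols with acid chlorides and the cinchona-alkaloid-catalysed intramolecular oxa-Michael addition of o-(α-substituted enoyl)phenols to 2,3-disubstituted chroman-4-ones, which have not been run in one flask or on an α-heteroaryl-β-aryl enone. The pyranone ring closes by 6-endo-trig oxa-Michael addition. C2 is set by the alkaloid (catalyst control, with the face chosen by the pseudoenantiomer used), and C3 by reversible protonation under the amine, which settles on the 2,3-trans (3R) arrangement with both large groups equatorial. The step needs attack of the ring carbon on the acyl carbon and not on C2 (which would lead to a 4-aryl-dihydrocoumarin), secured by the boron tether and the hard acyl chloride, and it needs the chalcone to stay open until the alkaloid is present, secured by full O-borylation; regiochemistry is no issue because the three CH positions of phloroglucinol are equivalent.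

**Step 8**
Reactants: 16 (2S,3R)-5,7-dihydroxy-3-[5-hydroxy-7-methoxy-2-(4-methoxyphenyl)-4-oxo-4H-chromen-3-yl]-2-(4-methoxyphenyl)chroman-4-one
Product: 17 (2S,3R)-5,7-dihydroxy-3-[(2S,3S)-5-hydroxy-7-methoxy-2-(4-methoxyphenyl)-4-oxochroman-3-yl]-2-(4-methoxyphenyl)chroman-4-one
Conditions: H2 (1–4 atm), 10% Pd/C, EtOAc–MeOH, rt; filtration, no acid or base
Reagents that add atoms: none
Why: Heterogeneous catalytic hydrogenation of a 2,3-disubstituted chromone is a syn addition that gives the cis-chromanone, and the face is chosen by C3, whose C–H bond eclipses the C2''-aryl side (allylic 1,3-strain) so that the anisyl-bearing C2 half of unit A blocks one face and hydrogen enters from the face next to the C4 carbonyl, which gives 2''S,3''S, while the neutral medium keeps the kinetic cis unit from epimerising.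

**Compound list**

1 | 1-ethynyl-4-methoxybenzene | C#Cc1ccc(OC)cc1 | starting material
2 | lithium (4-methoxyphenyl)acetylide | [Li]C#Cc1ccc(OC)cc1 | intermediate
3 | tert-butyl 3-(4-methoxyphenyl)prop-2-ynoate | COc1ccc(C#CC(=O)OC(C)(C)C)cc1 | intermediate
4 | tert-butyl (E)-3-(4-methoxyphenyl)-2-(tributylstannyl)prop-2-enoate | COc1ccc(/C=C(/[Sn](CCCC)(CCCC)CCCC)C(=O)OC(C)(C)C)cc1 | intermediate
5 | 5,7-dimethoxy-2-(4-methoxyphenyl)-4H-chromen-4-one (4',5,7-trimethoxyflavone) | COc1ccc(-c2cc(=O)c3c(OC)cc(OC)cc3o2)cc1 | starting material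
6 | 3-lithio-5,7-dimethoxy-2-(4-methoxyphenyl)-4H-chromen-4-one | [Li]c1c(-c2ccc(OC)cc2)oc2cc(OC)cc(OC)c2c1=O | intermediate
7 | 3-iodo-5,7-dimethoxy-2-(4-methoxyphenyl)-4H-chromen-4-one | COc1ccc(-c2oc3cc(OC)cc(OC)c3c(=O)c2I)cc1 | intermediate
8 | 5-(dichloroboryloxy)-3-iodo-7-methoxy-2-(4-methoxyphenyl)-4H-chromen-4-one | COc1ccc(-c2oc3cc(OC)cc(OB(Cl)Cl)c3c(=O)c2I)cc1 | intermediate
9 | 5-hydroxy-3-iodo-7-methoxy-2-(4-methoxyphenyl)-4H-chromen-4-one | COc1ccc(-c2oc3cc(OC)cc(O)c3c(=O)c2I)cc1 | intermediate
10 | tert-butyl (Z)-2-[5-hydroxy-7-methoxy-2-(4-methoxyphenyl)-4-oxo-4H-chromen-3-yl]-3-(4-methoxyphenyl)prop-2-enoate | COc1ccc(/C=C(\C(=O)OC(C)(C)C)c2c(-c3ccc(OC)cc3)oc3cc(OC)cc(O)c3c2=O)cc1 | intermediate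
11 | (Z)-2-[5-hydroxy-7-methoxy-2-(4-methoxyphenyl)-4-oxo-4H-chromen-3-yl]-3-(4-methoxyphenyl)prop-2-enoic acid | COc1ccc(/C=C(\C(=O)O)c2c(-c3ccc(OC)cc3)oc3cc(OC)cc(O)c3c2=O)cc1 | intermediate
12 | (Z)-2-[5-hydroxy-7-methoxy-2-(4-methoxyphenyl)-4-oxo-4H-chromen-3-yl]-3-(4-methoxyphenyl)prop-2-enoyl chloride | COc1ccc(/C=C(\C(Cl)=O)c2c(-c3ccc(OC)cc3)oc3cc(OC)cc(O)c3c2=O)cc1 | intermediate
13 | benzene-1,3,5-triol (phloroglucinol) | Oc1cc(O)cc(O)c1 | starting material
14 | (Z)-2-[5-(dichloroboryloxy)-7-methoxy-2-(4-methoxyphenyl)-4-oxo-4H-chromen-3-yl]-3-(4-methoxyphenyl)-1-[2,4,6-tris(dichloroboryloxy)phenyl]prop-2-en-1-one | COc1ccc(/C=C(\C(=O)c2c(OB(Cl)Cl)cc(OB(Cl)Cl)cc2OB(Cl)Cl)c2c(-c3ccc(OC)cc3)oc3cc(OC)cc(OB(Cl)Cl)c3c2=O)cc1 | intermediate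
15 | (Z)-2-[5-hydroxy-7-methoxy-2-(4-methoxyphenyl)-4-oxo-4H-chromen-3-yl]-3-(4-methoxyphenyl)-1-(2,4,6-trihydroxyphenyl)prop-2-en-1-one | COc1ccc(/C=C(\C(=O)c2c(O)cc(O)cc2O)c2c(-c3ccc(OC)cc3)oc3cc(OC)cc(O)c3c2=O)cc1 | intermediate
16 | (2S,3R)-5,7-dihydroxy-3-[5-hydroxy-7-methoxy-2-(4-methoxyphenyl)-4-oxo-4H-chromen-3-yl]-2-(4-methoxyphenyl)chroman-4-one | COc1ccc([C@H]2Oc3cc(O)cc(O)c3C(=O)[C@@H]2c2c(-c3ccc(OC)cc3)oc3cc(OC)cc(O)c3c2=O)cc1 | intermediate
17 | (2S,3R)-5,7-dihydroxy-3-[(2S,3S)-5-hydroxy-7-methoxy-2-(4-methoxyphenyl)-4-oxochroman-3-yl]-2-(4-methoxyphenyl)chroman-4-one | COc1ccc([C@H]2Oc3cc(O)cc(O)c3C(=O)[C@@H]2[C@@H]2C(=O)c3c(O)cc(OC)cc3O[C@@H]2c2ccc(OC)cc2)cc1 | target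

**Step count and risks**

Total step count: 8. Longest linear sequence: 6 steps (5 → 7 → 9 → 10 → 12 → 16 → 17).

Steps most likely to fail:

Step 7 (Proposed new method). The freed chalcone may close through an uncatalysed or acid-catalysed background pathway before the alkaloid takes control, which would erode the enantioselectivity. The boron-mediated C-acylation of the hindered acid chloride may be incomplete. The fallback sets out from 12 and 13 and uses known chemistry: AlCl3 in PhNO2–CH2Cl2 at rt, the classical one-operation Friedel–Crafts acylation and ring closure of phloroglucinol-type phenols with α-substituted enoyl chlorides, run under thermodynamic control. This should give the 2,3-trans hybrid as the racemate, that is 16 together with its (2R,3S) enantiomer F1. Separation on a polysaccharide chiral stationary phase then returns the route to 16.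

Step 8. Hydrogen uptake at the tetrasubstituted, doubly flanked C2''=C3'' bond may be slow. Delivery may go to the wrong face, since the facial bias rests on a conformational argument. A ketone may be over-reduced, a benzylic C–O bond hydrogenolysed, or the kinetic cis unit epimerised. The fallback sets out from 16 and replaces surface hydrogenation by ligand-controlled hydride delivery followed by a separate kinetic protonation. A copper hydride 1,4-hydrosilylation (Cu(OAc)2·H2O, the p-tol-BINAP enantiomer matched to hydride delivery on the C2'' face that leads to 2''S, excess PhMe2SiH, toluene) also silylates the three phenols. It should give the silyl enol ether (2S,3R)-5,7-bis[dimethyl(phenyl)silyloxy]-3-{(2R)-4,5-bis[dimethyl(phenyl)silyloxy]-7-methoxy-2-(4-methoxyphenyl)-2H-chromen-3-yl}-2-(4-methoxyphenyl)chroman-4-one F2, in which C2'' has the spatial arrangement of 17. Treatment with Bu4NF–AcOH in THF at −78 °C removes the silyl groups and protonates C3'' anti to the 2''-aryl group, which returns the route to 17.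

Step 5. Transmetalation between the two hindered partners may be slow, with competing protodestannylation or homocoupling. The fallback sets out from 4 and 9 and exchanges the roles of the partners. Iododestannylation of 4 (I2, CH2Cl2, 0 °C, retention) gives tert-butyl (E)-2-iodo-3-(4-methoxyphenyl)prop-2-enoate F3. Miyaura borylation of 9 (bis(pinacolato)diboron, PdCl2(dppf), KOAc, dioxane) gives 5-hydroxy-7-methoxy-2-(4-methoxyphenyl)-3-(4,4,5,5-tetramethyl-1,3,2-dioxaborolan-2-yl)-4H-chromen-4-one F4. Suzuki–Miyaura coupling of F4 with F3 (Pd(PPh3)4, K3PO4, dioxane–H2O) proceeds with retention of alkene geometry and returns the route to 10.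

**Further compounds**

F1 | step 7 | (2R,3S)-5,7-dihydroxy-3-[5-hydroxy-7-methoxy-2-(4-methoxyphenyl)-4-oxo-4H-chromen-3-yl]-2-(4-methoxyphenyl)chroman-4-one | COc1ccc([C@@H]2Oc3cc(O)cc(O)c3C(=O)[C@H]2c2c(-c3ccc(OC)cc3)oc3cc(OC)cc(O)c3c2=O)cc1
F2 | step 8 | (2S,3R)-5,7-bis[dimethyl(phenyl)silyloxy]-3-{(2R)-4,5-bis[dimethyl(phenyl)silyloxy]-7-methoxy-2-(4-methoxyphenyl)-2H-chromen-3-yl}-2-(4-methoxyphenyl)chroman-4-one | COc1ccc([C@H]2Oc3cc(O[Si](C)(C)c4ccccc4)cc(O[Si](C)(C)c4ccccc4)c3C(=O)[C@@H]2C2=C(O[Si](C)(C)c3ccccc3)c3c(O[Si](C)(C)c4ccccc4)cc(OC)cc3O[C@@H]2c2ccc(OC)cc2)cc1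
F3 | step 5 | tert-butyl (E)-2-iodo-3-(4-methoxyphenyl)prop-2-enoate | COc1ccc(/C=C(/I)C(=O)OC(C)(C)C)cc1
F4 | step 5 | 5-hydroxy-7-methoxy-2-(4-methoxyphenyl)-3-(4,4,5,5-tetramethyl-1,3,2-dioxaborolan-2-yl)-4H-chromen-4-one | COc1ccc(-c2oc3cc(OC)cc(O)c3c(=O)c2B2OC(C)(C)C(C)(C)O2)cc1
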